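**Plan**

1. Retrosynthesis: the lactol O–H is unmasked last from an (S)-1-(2-nitrophenyl)ethyl acetal. Before that, the seven-membered 1,4-dioxepinone ring is cut at the diaryl ether bond (ring-A oxygen to C-4 of the isobenzofuranone ring B) and at the bond from the ester carbonyl carbon to C-3 of ring A. This gives atranol and a ring-B aryl(anisyl)iodonium salt that already carries the carbonyl on O-5 as an S-methyl thiocarbonate; the salt goes back via a phthalide to 3,5-dimethoxy-4-methylbenzoic acid.
2. Forward: ring B is built first (phthalide by directed lithiation/CO2, iodination at the only free ring carbon, thiocarbonates, double benzylic bromination to set the lactol level at C-3 and the CH2OAc arm, acetal formation, epimer separation, then iodine(III)). Ring A is atranol (two steps). The two halves are joined and the seven-membered ring is closed in one flask (step 12); photolysis ends the route.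
3. Enabling feature: atranol is C2v-symmetric, so its two OH groups and its two ring CH are pairwise equivalent. In ring B the single unsubstituted carbon C-4 is ortho to O-5, so C-4–I(III) plus O-5–C(=O)SMe is a 1,4-bis-electrophile for the O/C-3 1,3-bis-nucleophile of atranol. The result is a formal (3+4) annulation to the dibenzo-1,4-dioxepinone ring, run as two stages in one flask.
4. Stereochemistry: the lactol carbon is formed racemic (step 6) and converted into a pair of diastereomeric acetals with (S)-1-(2-nitrophenyl)ethanol (step 7). The (3S) epimer is obtained by separation with acid-catalysed recycling of the (3R) epimer (step 8), is carried as a configurationally stable acetal, and is released by photolysis that does not touch the bonds at the stereocentre (retention, S).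

Key step: step 12

Remark 1: the free lactol is a cyclic hemiacetal of a 2-formylbenzoic acid and can epimerise by ring–chain tautomerism; it is therefore set free only in the last step under neutral conditions and should be kept cold and away from base.
Remark 2: (S)-1-(2-nitrophenyl)ethanol is taken as commercial (otherwise CBS reduction of 2'-nitroacetophenone); all compounds that carry the nitrophenylethyl group are handled in amber glassware.
Remark 3: the two C-3 epimeric acetals of step 7 are assumed to be separable as diastereomers; the configuration at C-3 is to be assigned by X-ray diffraction (iodine as heavy atom, the auxiliary as internal reference) before the material is carried on.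

**Route**

Step 1
Reactants: 1 3,5-dimethoxy-4-methylbenzoic acid
Product: 2 (3,5-dimethoxy-4-methylphenyl)methanol
Conditions: BH3·THF, THF, 0 °C to rt; MeOH, aq. work-up
Reagents that add atoms: none
Why: Borane reduction of an aromatic carboxylic acid to the benzyl alcohol should proceed cleanly, the aryl ethers being inert.

Step 2
Reactants: 2 (3,5-dimethoxy-4-methylphenyl)methanol
Product: 5 5,7-dimethoxy-6-methyl-3H-isobenzofuran-1-one, via dilithio species 3 (not isolated), via hydroxy acid 4 (not isolated)
Conditions: n-BuLi (2.3 equiv), TMEDA, toluene, 0 °C to rt; CO2, −78 °C; aq. HCl, rt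
Reagents that add atoms: carbon dioxide, O=C=O
Why: Directed ortho-metalation (CH2OLi and OMe cooperate at C-2; the site between the two OMe groups is blocked by the methyl group), carboxylation and acid lactonisation should give the phthalide with its carbonyl next to OMe.

Step 3
Reactants: 5 5,7-dimethoxy-6-methyl-3H-isobenzofuran-1-one
Product: 6 5,7-dihydroxy-6-methyl-3H-isobenzofuran-1-one
Conditions: BBr3 (3 equiv), CH2Cl2, −78 °C to rt; H2O
Reagents that add atoms: none
Why: Lewis-acid cleavage of both aryl methyl ethers (BBr3 demethylation) should leave the lactone intact.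

Step 4
Reactants: 6 5,7-dihydroxy-6-methyl-3H-isobenzofuran-1-one
Product: 7 5,7-dihydroxy-4-iodo-6-methyl-3H-isobenzofuran-1-one
Conditions: NIS (1.05 equiv), MeCN, 0 °C
Reagents that add atoms: N-iodosuccinimide, O=C1CCC(=O)N1I
Why: Electrophilic aromatic iodination can only occur at C-4, the one unsubstituted ring carbon, which is ortho to 5-OH and para to 7-OH.

Step 5
Reactants: 7 5,7-dihydroxy-4-iodo-6-methyl-3H-isobenzofuran-1-one
Product: 8 4-iodo-6-methyl-5,7-bis[(methylsulfanyl)carbonyloxy]-3H-isobenzofuran-1-one
Conditions: MeSC(O)Cl (2.4 equiv), Et3N, DMAP (cat.), CH2Cl2, 0 °C to rt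
Reagents that add atoms: S-methyl chlorothioformate, CSC(=O)Cl
Why: O-acylation of both phenols with a chlorothioformate should install the latent ester carbonyl on O-5 and a protecting group of the same kind on O-7, both inert to radicals, acid and weak nucleophiles.

Step 6
Reactants: 8 4-iodo-6-methyl-5,7-bis[(methylsulfanyl)carbonyloxy]-3H-isobenzofuran-1-one
Product: 9 rac-3-bromo-6-(bromomethyl)-4-iodo-5,7-bis[(methylsulfanyl)carbonyloxy]-3H-isobenzofuran-1-one
Conditions: NBS (2.2 equiv), AIBN (cat.), PhCF3, 85 °C
Reagents that add atoms: N-bromosuccinimide, O=C1CCC(=O)N1Br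
Why: Wohl–Ziegler bromination should take one hydrogen from each benzylic site (the C-3 methylene and the 6-methyl group) because the ring has no free position and both phenols are acylated; C-3 forms racemic.

Step 7
Reactants: 9 rac-3-bromo-6-(bromomethyl)-4-iodo-5,7-bis[(methylsulfanyl)carbonyloxy]-3H-isobenzofuran-1-one; 10 (S)-1-(2-nitrophenyl)ethanol
Product: 12 6-(acetoxymethyl)-4-iodo-5,7-bis[(methylsulfanyl)carbonyloxy]-3-[(1S)-1-(2-nitrophenyl)ethoxy]-3H-isobenzofuran-1-one as the mixture of both C-3 epimers, via bromomethyl acetal 11 (not isolated)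
Conditions: 10 (1.1 equiv), 2,6-lutidine, MeCN, rt to 40 °C; then KOAc, 18-crown-6 (cat.), rt
Reagents that add atoms: potassium acetate, CC(=O)[O-].[K+]
Why: SN1 alcoholysis of the 3-bromophthalide (the much more reactive, oxocarbenium-forming bromide) followed by SN2 acetate displacement at the benzylic bromide should give the acetal acetate; the planar cation is attacked from both faces, so the product is expected as a mixture of the (3S) and (3R) epimers, which are diastereomers because of the (1S) auxiliary.

Step 8
Reactants: 12 the acetal acetate as the mixture of both C-3 epimers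
Product: 13 (3S)-6-(acetoxymethyl)-4-iodo-5,7-bis[(methylsulfanyl)carbonyloxy]-3-[(1S)-1-(2-nitrophenyl)ethoxy]-3H-isobenzofuran-1-one
Conditions: separation of the C-3 epimers on silica (or fractional crystallisation); (3R) fraction: TsOH (10 mol%), 4 Å MS, PhMe, 70 °C, then back to the separation
Reagents that add atoms: none
Why: Resolution by diastereomer separation with recycling: the epimers differ only at the acyloxy-alkoxy acetal carbon, and acid-catalysed epimerisation of this pseudo-ester through the phthalidyl oxocarbenium ion (or its ring-opened form) should return the unwanted (3R) epimer to the mixture, so that the material converges on the (3S,1'S) isomer; no other centre is affected.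

Step 9
Reactants: 13 the (3S,1'S) acetal acetate
Product: 15 (4-methoxyphenyl)(ring-B aryl)iodonium tosylate (aryl of 13 bound through C-4), via hydroxy(tosyloxy)iodane 14 (not isolated)
Conditions: mCPBA (1.2 equiv), TsOH·H2O (1.2 equiv), CH2Cl2/CF3CH2OH 1:1, 0 °C to rt, short reaction time; then anisole (1.5 equiv), rt
Reagents that add atoms: anisole, COc1ccccc1; p-toluenesulfonic acid, Cc1ccc(S(=O)(=O)O)cc1
Why: The one-pot diaryliodonium synthesis (oxidation of ArI to the Koser-type λ3-iodane, then para-selective SEAr on anisole) should work because the acyl-deactivated thiocarbonate sulfur is a poor partner for the peracid and the electron-poor pseudo-ester acetal should ionise only slowly in acid at or below rt, unlike under the hot conditions of step 8, so the acetal centre should keep its configuration.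

Step 10
Reactants: 16 3,5-dimethoxytoluene
Product: 18 2,6-dimethoxy-4-methylbenzaldehyde, via aryllithium 17 (not isolated)
Conditions: n-BuLi, TMEDA, Et2O, 0 °C to rt; DMF; aq. HCl
Reagents that add atoms: N,N-dimethylformamide, CN(C)C=O
Why: Directed ortho-metalation between the two methoxy groups followed by formylation with DMF is the standard entry to this aldehyde.

Step 11
Reactants: 18 2,6-dimethoxy-4-methylbenzaldehyde
Product: 19 atranol (2,6-dihydroxy-4-methylbenzaldehyde)
Conditions: BBr3, CH2Cl2, −78 °C to rt; H2O
Reagents that add atoms: none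
Why: BBr3 demethylation of both ethers, assisted by chelation to the ortho formyl group, should give the symmetric dihydroxy aldehyde.

Step 12
Reactants: 15 (4-methoxyphenyl)(ring-B aryl)iodonium tosylate; 19 atranol
Product: 22 galbinic acid (1S)-1-(2-nitrophenyl)ethyl acetal with (S) configuration at the acetal carbon, via diaryl ether 20 (not isolated), via acyl triflate 21 (not isolated)
Conditions: (i) 19 (1.2 equiv), KOtBu (1.2 equiv), THF, 0 °C; 15, rt; (ii) same flask, THF removed, ClCH2CH2Cl (5 mM), 2,6-di-tert-butyl-4-methylpyridine (3 equiv), AgOTf (2.5 equiv), 4 Å MS, 0 °C to rt; aq. NaHCO3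
Reagents that add atoms: none
Why: Proposed new method: in stage (i) the potassium phenoxide of 19 exchanges onto iodine(III) of 15 and reductive ligand coupling transfers the ring-B aryl (ipso C-4) to oxygen, giving diaryl ether 20 and 4-iodoanisole; this is the known metal-free O-arylation of phenols by diaryliodonium salts. In stage (ii) silver(I) binds the sulfur of the O-aryl S-methyl thiocarbonates, AgSMe leaves, and the aryloxycarbonyl triflate on O-5 (an acylium equivalent) acylates C-3 of the atranol ring, the carbon ortho to the new ether oxygen and para to the free OH, with the proton passing to the hindered pyridine; the closest known reactions are silver-promoted acyl transfer from thioesters and the Lewis-acid Friedel–Crafts closure of 2-arylphenyl chloroformates to benzocoumarins. The seven-membered dioxepinone ring closes by intramolecular Friedel–Crafts acylation (arene carbon onto the exocyclic acyl carbon through a seven-membered transition state); no stereocentre is formed and the acetal carbon is not touched. Ring B should be transferred in preference to anisyl because it is di-ortho-substituted and more electron-poor, and O-arylation should beat C-arylation because the phenoxide is stabilised by the formyl group; which OH and which CH of 19 react does not matter because 19 is C2v-symmetric. The thiocarbonate should ignore the weakly nucleophilic phenoxide in stage (i) and be switched on only by Ag(I), and only C-3 of ring A can reach the O-5 acyl group. The O-7 acyl triflate in 21 has no partner and should hydrolyse with loss of CO2 on quench, which frees the 7-OH.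

Step 13
Reactants: 22 galbinic acid (1S)-1-(2-nitrophenyl)ethyl acetal
Product: 23 galbinic acid
Conditions: hν (365 nm), MeCN/H2O 9:1, 10 °C, argon; cold neutral work-up
Reagents that add atoms: none
Why: o-Nitrobenzyl photodeprotection (aci-nitro, then hemiketal, then 2-nitrosoacetophenone), as used for photolabile o-nitrobenzyl glycosides, cleaves only the auxiliary side of the acetal oxygen, so the lactol carbon should keep its (S) configuration.

**Compound list**

1 | 3,5-dimethoxy-4-methylbenzoic acid | COc1cc(C(=O)O)cc(OC)c1C | starting material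
2 | (3,5-dimethoxy-4-methylphenyl)methanol | COc1cc(CO)cc(OC)c1C | intermediate
3 | C,O-dilithio species (2-lithio benzylic alkoxide) | [Li]OCc1cc(OC)c(C)c(OC)c1[Li] | intermediate
4 | 2-(hydroxymethyl)-4,6-dimethoxy-5-methylbenzoic acid | OCc1cc(OC)c(C)c(OC)c1C(=O)O | intermediate
5 | 5,7-dimethoxy-6-methyl-3H-isobenzofuran-1-one | O=C1OCc2cc(OC)c(C)c(OC)c12 | intermediate
6 | 5,7-dihydroxy-6-methyl-3H-isobenzofuran-1-one | O=C1OCc2cc(O)c(C)c(O)c12 | intermediate
7 | 5,7-dihydroxy-4-iodo-6-methyl-3H-isobenzofuran-1-one | O=C1OCc2c(I)c(O)c(C)c(O)c12 | intermediate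
8 | 4-iodo-6-methyl-5,7-bis[(methylsulfanyl)carbonyloxy]-3H-isobenzofuran-1-one | O=C1OCc2c(I)c(OC(=O)SC)c(C)c(OC(=O)SC)c12 | intermediate
9 | rac-3-bromo-6-(bromomethyl)-4-iodo-5,7-bis[(methylsulfanyl)carbonyloxy]-3H-isobenzofuran-1-one | O=C1OC(Br)c2c(I)c(OC(=O)SC)c(CBr)c(OC(=O)SC)c12 | intermediate
10 | (S)-1-(2-nitrophenyl)ethanol | C[C@H](O)c1ccccc1[N+](=O)[O-] | starting material
11 | 6-(bromomethyl)-4-iodo-5,7-bis[(methylsulfanyl)carbonyloxy]-3-[(1S)-1-(2-nitrophenyl)ethoxy]-3H-isobenzofuran-1-one, C-3 epimer mixture | O=C1OC(O[C@@H](C)c3ccccc3[N+](=O)[O-])c2c(I)c(OC(=O)SC)c(CBr)c(OC(=O)SC)c12 | intermediate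
12 | 6-(acetoxymethyl)-4-iodo-5,7-bis[(methylsulfanyl)carbonyloxy]-3-[(1S)-1-(2-nitrophenyl)ethoxy]-3H-isobenzofuran-1-one, C-3 epimer mixture | CC(=O)OCc1c(OC(=O)SC)c2c(c(I)c1OC(=O)SC)C(O[C@@H](C)c1ccccc1[N+](=O)[O-])OC2=O | intermediate
13 | (3S)-6-(acetoxymethyl)-4-iodo-5,7-bis[(methylsulfanyl)carbonyloxy]-3-[(1S)-1-(2-nitrophenyl)ethoxy]-3H-isobenzofuran-1-one | CC(=O)OCc1c(OC(=O)SC)c2c(c(I)c1OC(=O)SC)[C@@H](O[C@@H](C)c1ccccc1[N+](=O)[O-])OC2=O | intermediate
14 | [hydroxy(tosyloxy)iodo] derivative of 13 (λ3-iodane at C-4) | CC(=O)OCc1c(OC(=O)SC)c2c(c(I(O)OS(=O)(=O)c3ccc(C)cc3)c1OC(=O)SC)[C@@H](O[C@@H](C)c1ccccc1[N+](=O)[O-])OC2=O | intermediate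
15 | (4-methoxyphenyl)(ring-B aryl)iodonium tosylate (aryl of 13 bound through C-4) | CC(=O)OCc1c(OC(=O)SC)c2c(c([I+]c3ccc(OC)cc3)c1OC(=O)SC)[C@@H](O[C@@H](C)c1ccccc1[N+](=O)[O-])OC2=O.Cc1ccc(S(=O)(=O)[O-])cc1 | intermediate
16 | 3,5-dimethoxytoluene | COc1cc(C)cc(OC)c1 | starting material
17 | 2,6-dimethoxy-4-methylphenyllithium | COc1cc(C)cc(OC)c1[Li] | intermediate
18 | 2,6-dimethoxy-4-methylbenzaldehyde | COc1cc(C)cc(OC)c1C=O | intermediate
19 | atranol (2,6-dihydroxy-4-methylbenzaldehyde) | Cc1cc(O)c(C=O)c(O)c1 | intermediate
20 | diaryl ether (13 with iodine replaced by the 2-formyl-3-hydroxy-5-methylphenoxy group) | CC(=O)OCc1c(OC(=O)SC)c2c(c(Oc3cc(C)cc(O)c3C=O)c1OC(=O)SC)[C@@H](O[C@@H](C)c1ccccc1[N+](=O)[O-])OC2=O | intermediate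
21 | depsidone acetal carrying C(=O)OSO2CF3 on O-7 of ring B (seven-membered lactone closed) | CC(=O)OCc1c(OC(=O)OS(=O)(=O)C(F)(F)F)c2c(c3c1OC(=O)c1c(C)cc(O)c(C=O)c1O3)[C@@H](O[C@@H](C)c1ccccc1[N+](=O)[O-])OC2=O | intermediate
22 | galbinic acid (1S)-1-(2-nitrophenyl)ethyl acetal, (S) at the acetal carbon | CC(=O)OCc1c(O)c2c(c3c1OC(=O)c1c(C)cc(O)c(C=O)c1O3)[C@@H](O[C@@H](C)c1ccccc1[N+](=O)[O-])OC2=O | intermediate
23 | galbinic acid | CC(=O)OCc1c(O)c2c(c3c1OC(=O)c1c(C)cc(O)c(C=O)c1O3)[C@@H](O)OC2=O | target

**Count and risks**

Total steps: 13. Longest linear sequence: 11 (steps 1–9, 12, 13); steps 10–11 form the second branch.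

Steps most likely to fail:

1. Step 12 (proposed new method). The silver-generated acyl electrophile may be captured intermolecularly by the free ring-A phenol (oligomeric carbonates) instead of closing the ring at carbon, or the phenoxide may attack the thiocarbonate before aryl transfer. The fallback sets out from diaryl ether 20, isolated after the first stage alone, and comes back to the route at 22. Iodination para to the free OH of ring A (NIS, cat. TFA, MeCN, 0 °C) should give the ring-A iodide of the diaryl ether F1. Silver-assisted hydrolysis of both thiocarbonates (AgOTf, wet MeCN) should give the iodo diphenol F2. Palladium-catalysed intramolecular aryloxycarbonylation (Pd(OAc)2, Xantphos, CO 1 atm, iPr2NEt, toluene, 80 °C), a known entry to dibenzo[b,e][1,4]dioxepin-11-ones, then closes the lactone with the carbonyl carbon coming from CO and gives 22.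

2. Step 9. The hindered, electron-poor aryl iodide may be oxidised so slowly that the peracid attacks the sulfur of the thiocarbonates instead. The fallback sets out from 13 and comes back at 15; sulfur is introduced only after the iodine has been oxidised, and the ring carries electron-releasing silyl ethers during the oxidation. From 13, silver-assisted hydrolysis (AgOTf, wet MeCN) should give the iodo diol F3. Silylation (TIPSOTf, 2,6-lutidine) gives the bis(triisopropylsilyl) ether F4. The same one-pot oxidation and anisole coupling gives the silylated iodonium tosylate F5. Acidic desilylation (HF·pyridine, THF) gives the iodonium diol tosylate F6. Acylation with MeSC(O)Cl and 2,6-lutidine at −20 °C rejoins the route at 15.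

3. Step 13. The photolysis may stall through competing light absorption by the hydroxybenzaldehyde/depsidone chromophore, or secondary photochemistry at the o-hydroxybenzyl acetate may consume product. The fallback is a reductive release that sets out from 22 and comes back at 23. Reduction of the nitro group (Zn, NH4Cl, THF/H2O, 0 °C) should give the aminophenyl acetal F7. Its o-aminobenzylic ether should fragment by 1,4-elimination in pH 5 buffer at rt (self-immolative cleavage on the auxiliary side), giving 23 with the bonds at the lactol carbon untouched.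

Further compounds
F1 | step 12 | ring-A iodide of diaryl ether 20 (iodine ortho to the ether oxygen, para to the free OH) | CC(=O)OCc1c(OC(=O)SC)c2c(c(Oc3c(I)c(C)cc(O)c3C=O)c1OC(=O)SC)[C@@H](O[C@@H](C)c1ccccc1[N+](=O)[O-])OC2=O
F2 | step 12 | iodo diphenol (F1 with both thiocarbonates cleaved to OH) | CC(=O)OCc1c(O)c2c(c(Oc3c(I)c(C)cc(O)c3C=O)c1O)[C@@H](O[C@@H](C)c1ccccc1[N+](=O)[O-])OC2=O
F3 | step 9 | iodo diol (13 with both thiocarbonates cleaved to OH) | CC(=O)OCc1c(O)c2c(c(I)c1O)[C@@H](O[C@@H](C)c1ccccc1[N+](=O)[O-])OC2=O
F4 | step 9 | 5,7-bis(triisopropylsilyl) ether of F3 | CC(=O)OCc1c(O[Si](C(C)C)(C(C)C)C(C)C)c2c(c(I)c1O[Si](C(C)C)(C(C)C)C(C)C)[C@@H](O[C@@H](C)c1ccccc1[N+](=O)[O-])OC2=O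
F5 | step 9 | (4-methoxyphenyl)iodonium tosylate from F4 | CC(=O)OCc1c(O[Si](C(C)C)(C(C)C)C(C)C)c2c(c([I+]c3ccc(OC)cc3)c1O[Si](C(C)C)(C(C)C)C(C)C)[C@@H](O[C@@H](C)c1ccccc1[N+](=O)[O-])OC2=O.Cc1ccc(S(=O)(=O)[O-])cc1
F6 | step 9 | iodonium diol tosylate (F5 with both silyl ethers cleaved) | CC(=O)OCc1c(O)c2c(c([I+]c3ccc(OC)cc3)c1O)[C@@H](O[C@@H](C)c1ccccc1[N+](=O)[O-])OC2=O.Cc1ccc(S(=O)(=O)[O-])cc1
F7 | step 13 | aminophenyl acetal (22 with NO2 reduced to NH2) | CC(=O)OCc1c(O)c2c(c3c1OC(=O)c1c(C)cc(O)c(C=O)c1O3)[C@@H](O[C@@H](C)c1ccccc1N)OC2=O
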